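**Retrosynthetic overview**

1. Late disconnections: the C17 acid comes from its 4‑methoxybenzyl ester, the C12–C13 bond from Negishi coupling of a C12 alkylzinc with 3‑bromofuran‑2(5H)‑one, and the 6α‑tiglate from Mitsunobu inversion of the 6β‑alcohol obtained from the 6‑ketone.
2. The strategy rests on the C9–C10 bond of ring B, which joins the quaternary C10 (β‑methyl C20) to C9 with its hydrogen α, anti to that methyl. It is made by light‑driven conrotatory six‑electron closure of the triene C10=C5–C6=C7–C8=C9, giving ring B as the 5,7‑diene with the C6 oxygen as a silyl enol ether.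
3. In the precursor C17 and the C12 oxygen are tied as a δ‑lactone, so C8=C9 is endocyclic in a 5,6‑dihydropyran‑2‑one. This fixes C11 outside and H‑9 inside and rules out the C8=C9 isomerisation that would scramble C9 in an open‑chain enoate.
4. The triene comes from a ketone by O‑silylation; this should give the C5/C8‑trans isomer, and the C5/C8‑cis isomer that closes is formed in the flask by light. The ketone comes from β‑cyclocitral by zinc Barbier allylation, oxidation and ring‑closing metathesis.
5. Ring order: ring A is bought (β‑cyclocitral), the lactone ring is made by metathesis, ring B by photocyclisation; the lactone is then opened and the butenolide ring attached by cross‑coupling.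

Key step: step 6

Remark: labdane numbering is used (C20 is the β‑methyl on C10); 3‑bromofuran‑2(5H)‑one is taken as purchasable, and which enantiomer of the oxazaborolidine leads to the 9α‑H,10β‑methyl series must be found by experiment.

**Route**

Step 1
Reactants: 1 2‑(bromomethyl)acrylic acid; 2 but‑3‑en‑1‑ol
Product: 3 but‑3‑en‑1‑yl 2‑(bromomethyl)prop‑2‑enoate
Conditions: TsOH·H2O (cat.), benzene, reflux, Dean–Stark trap
Reagents that add atoms: none
Why: Fischer esterification driven by azeotropic removal of water; the allylic bromide and the acrylate tolerate acid, as in the standard preparation of the ethyl ester.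

Step 2
Reactants: 3 but‑3‑en‑1‑yl 2‑(bromomethyl)prop‑2‑enoate; 4 β‑cyclocitral
Product: 6 but‑3‑en‑1‑yl 4‑hydroxy‑2‑methylidene‑4‑(2,6,6‑trimethylcyclohex‑1‑en‑1‑yl)butanoate (racemic carbinol), via allylzinc bromide 5 (not isolated)
Conditions: Zn dust, THF/sat. aq. NH4Cl, 0 °C to rt
Reagents that add atoms: zinc, [Zn] (held only in intermediate 5)
Why: Barbier allylation with a 2‑(alkoxycarbonyl)allylzinc adds to the hindered, non‑enolisable aldehyde and forms C6–C7; the allyl unit is symmetric so there is no regiochemical issue, and the racemic carbinol centre is removed in step 3.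

Step 3
Reactants: 6 hydroxy ester
Product: 7 but‑3‑en‑1‑yl 2‑methylidene‑4‑oxo‑4‑(2,6,6‑trimethylcyclohex‑1‑en‑1‑yl)butanoate
Conditions: Dess–Martin periodinane, pyridine, CH2Cl2, 0 °C to rt
Reagents that add atoms: none
Why: Dess–Martin oxidation handles hindered allylic alcohols under near‑neutral conditions, which keeps the β,γ‑unsaturated ketone from moving into conjugation.

Step 4
Reactants: 7 keto ester
Product: 8 3‑[2‑oxo‑2‑(2,6,6‑trimethylcyclohex‑1‑en‑1‑yl)ethyl]‑5,6‑dihydro‑2H‑pyran‑2‑one
Conditions: second‑generation Grubbs catalyst RuCl2(=CHPh)(PCy3)(H2IMes) (5 mol %), CH2Cl2 (5 mM), 40 °C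
Reagents that add atoms: none
Why: ring‑closing metathesis between the terminal alkene and the 1,1‑disubstituted acrylate closes the unsaturated δ‑lactone as it does for methacrylates of homoallylic alcohols; the tetrasubstituted ring‑A alkene is inert, and the new C8=C9 bond is locked in the ring with C11 cis to C17.

Step 5
Reactants: 8 keto lactone
Product: 9 3‑[(Z)‑2‑(tert‑butyldimethylsilyloxy)‑2‑(2,6,6‑trimethylcyclohex‑1‑en‑1‑yl)ethenyl]‑5,6‑dihydro‑2H‑pyran‑2‑one (silyloxy group cis to the lactone ring, C5 and C8 trans)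
Conditions: TBSOTf, Et3N, CH2Cl2, 0 °C
Reagents that add atoms: tert‑butyldimethylsilyl trifluoromethanesulfonate, CC(C)(C)[Si](C)(C)OS(=O)(=O)C(F)(F)F
Why: soft enolisation of the ketone towards C7, its only α‑CH2, with silylation on oxygen only; the Z isomer is expected because the twisted, bulky cyclohexenyl group prefers to sit cis to hydrogen (A(1,3) strain), as with mesityl ketones, and any E isomer formed reacts the same way in step 6.

Step 6
Reactants: 9 (Z)‑silyl dienol ether triene
Product: 11 6‑(tert‑butyldimethylsilyloxy)‑13,14,15,16‑tetranorlabda‑5,7‑dien‑17,12‑olide (9α‑H, 10β‑CH3), via C5/C8‑cis triene 10 (not isolated)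
Conditions: the appropriate enantiomer of 3,3‑diphenyl‑1‑(2‑methylphenyl)tetrahydro‑1H,3H‑pyrrolo[1,2‑c][1,3,2]oxazaborole (0.5 equiv), AlBr3 (0.4 equiv), CH2Cl2 (10 mM, degassed), −75 °C, hν (405 nm LED)
Reagents that add atoms: none
Why: Proposed new method: the Lewis acid binds the lactone carbonyl of 9 and shifts its absorption towards the visible so that only the complex is excited; the excited complex first isomerises about C6=C7 to the folded C5/C8‑cis triene 10 (tachysterol‑to‑previtamin type), and 10 then closes from the singlet excited state by conrotatory six‑electron electrocyclisation, forming the C9–C10 σ bond. The closest known reaction types are the conrotatory photochemical hexatriene‑to‑cyclohexadiene closure of previtamin D and enantioselective photoreactions of enones and unsaturated lactones bound to AlBr3‑activated chiral oxazaborolidines; silyloxy dienes are tolerated by such Lewis acids at this temperature in Diels–Alder reactions. Ring B is closed by electrocyclic ring closure between the triene termini C9 and C10 and emerges as the 5,7‑diene. The relative configuration (C20 and C11 on the same face, hence H‑9 anti to C20) follows from conrotation, because ring A holds C20 inside and the lactone ring holds C11 outside; the absolute configuration at C9 and C10 is set by the catalyst, which must shield one face of the bound lactone so that only one helical conformer of 10 closes. The step needs closure to outrun the thermal 1,7‑hydrogen shift from C20 and the photochemical reopening of 11, which the low temperature and irradiation at the red edge of the triene complex are meant to secure, while the lactone tether excludes C8=C9 isomerisation and photodeconjugation.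

Step 7
Reactants: 11 silyl dienol ether lactone
Product: 12 6‑oxo‑13,14,15,16‑tetranorlabd‑7‑en‑17,12‑olide (5α‑H, 9α‑H, 10β‑CH3)
Conditions: 1 M HCl, THF, 0 °C
Reagents that add atoms: none
Why: acid hydrolysis of the silyl enol ether protonates C5 from the open α face (the β face is blocked by C20 and the 4β‑methyl), and enolisation towards C5 gives the trans ring fusion under thermodynamic control in any case; C9 is untouched because mild acid does not enolise towards the γ position and the lactone holds C11 equatorial.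

Step 8
Reactants: 12 keto lactone
Product: 13 6β‑hydroxy‑13,14,15,16‑tetranorlabd‑7‑en‑17,12‑olide
Conditions: NaBH4, CeCl3·7H2O, MeOH/CH2Cl2, −78 °C
Reagents that add atoms: none
Why: Luche reduction gives 1,2‑reduction of the enone and leaves the lactone; hydride enters from the α face, away from the two syn‑axial methyl groups (C20 and 4β‑CH3), giving the axial 6β‑alcohol.

Step 9
Reactants: 13 6β‑alcohol; 14 tiglic acid
Product: 15 6α‑[(E)‑2‑methylbut‑2‑enoyloxy]‑13,14,15,16‑tetranorlabd‑7‑en‑17,12‑olide
Conditions: PPh3, DIAD, toluene, 0 °C to rt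
Reagents that add atoms: none
Why: Mitsunobu esterification with SN2 inversion; the carboxylate attacks the activated allylic C6 from the open α face, anti to the axial leaving group, which sets the 6α (equatorial) ester.

Step 10
Reactants: 15 tiglate lactone
Product: 17 4‑methoxybenzyl 12‑hydroxy‑6α‑tigloyloxy‑13,14,15,16‑tetranorlabd‑7‑en‑17‑oate, via lithium hydroxy carboxylate 16 (not isolated)
Conditions: LiOH·H2O (1.1 equiv), THF/H2O, 0 °C; evaporate; 4‑methoxybenzyl chloride, Bu4NI (cat.), DMF, rt
Reagents that add atoms: lithium hydroxide, [Li+].[OH-]; 4‑methoxybenzyl chloride, COc1ccc(CCl)cc1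
Why: saponification is selective because a δ‑lactone is far more reactive towards hydroxide than the hindered, α‑branched unsaturated secondary tiglate; the carboxylate is then O‑alkylated, and C9–H is no longer acidic once the ketone is gone.

Step 11
Reactants: 17 hydroxy ester
Product: 18 4‑methoxybenzyl 12‑iodo‑6α‑tigloyloxy‑13,14,15,16‑tetranorlabd‑7‑en‑17‑oate
Conditions: I2, PPh3, imidazole, CH2Cl2, 0 °C
Reagents that add atoms: iodine, II
Why: Appel iodination of the primary alcohol is fast and near neutral, so it outpaces relactonisation and leaves both esters intact.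

Step 12
Reactants: 18 primary iodide; 19 3‑bromofuran‑2(5H)‑one
Product: 21 4‑methoxybenzyl 6α‑tigloyloxylabda‑7,13‑dien‑16,15‑olid‑17‑oate, via alkylzinc iodide 20 (not isolated)
Conditions: Zn dust (activated with BrCH2CH2Br and TMSCl), LiCl, THF, 30 °C; then 19, Pd2(dba)3 (2.5 mol %), SPhos (10 mol %), THF, rt
Reagents that add atoms: zinc, [Zn] (held only in intermediate 20)
Why: LiCl‑assisted zinc insertion into a primary iodide tolerates esters, and Negishi sp3–sp2 coupling with the alkenyl bromide forms C12–C13; the bulky biaryl phosphine favours reductive elimination over β‑hydride loss.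

Step 13
Reactants: 21 4‑methoxybenzyl ester
Product: 22 6α‑tigloyloxylabda‑7,13‑dien‑16,15‑olid‑17‑oic acid (5S,6S,9R,10R), CNP0245290.2
Conditions: TFA, anisole, CH2Cl2, 0 °C
Reagents that add atoms: none
Why: acidolysis of the 4‑methoxybenzyl ester, with the benzylic cation trapped by anisole; the tiglate, the butenolide and the allylic C6–O bond (its cation is disfavoured by the C8 carboxyl) survive.

**Compound list**

1 | 2‑(bromomethyl)acrylic acid | C=C(CBr)C(=O)O | starting material
2 | but‑3‑en‑1‑ol | C=CCCO | starting material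
3 | but‑3‑en‑1‑yl 2‑(bromomethyl)prop‑2‑enoate | C=CCCOC(=O)C(=C)CBr | intermediate
4 | β‑cyclocitral | CC1=C(C=O)C(C)(C)CCC1 | starting material
5 | [2‑(but‑3‑enyloxycarbonyl)allyl]zinc bromide | C=CCCOC(=O)C(=C)C[Zn]Br | intermediate
6 | but‑3‑en‑1‑yl 4‑hydroxy‑2‑methylidene‑4‑(2,6,6‑trimethylcyclohex‑1‑en‑1‑yl)butanoate (racemic) | CC1=C(C(O)CC(=C)C(=O)OCCC=C)C(C)(C)CCC1 | intermediate
7 | but‑3‑en‑1‑yl 2‑methylidene‑4‑oxo‑4‑(2,6,6‑trimethylcyclohex‑1‑en‑1‑yl)butanoate | CC1=C(C(=O)CC(=C)C(=O)OCCC=C)C(C)(C)CCC1 | intermediate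
8 | 3‑[2‑oxo‑2‑(2,6,6‑trimethylcyclohex‑1‑en‑1‑yl)ethyl]‑5,6‑dihydro‑2H‑pyran‑2‑one | CC1=C(C(=O)CC2=CCCOC2=O)C(C)(C)CCC1 | intermediate
9 | 3‑[(Z)‑2‑(tert‑butyldimethylsilyloxy)‑2‑(2,6,6‑trimethylcyclohex‑1‑en‑1‑yl)ethenyl]‑5,6‑dihydro‑2H‑pyran‑2‑one (C5/C8 trans) | CC1=C(/C(O[Si](C)(C)C(C)(C)C)=C/C2=CCCOC2=O)C(C)(C)CCC1 | intermediate
10 | 3‑[(E)‑2‑(tert‑butyldimethylsilyloxy)‑2‑(2,6,6‑trimethylcyclohex‑1‑en‑1‑yl)ethenyl]‑5,6‑dihydro‑2H‑pyran‑2‑one (C5/C8 cis) | CC1=C(/C(O[Si](C)(C)C(C)(C)C)=C\C2=CCCOC2=O)C(C)(C)CCC1 | intermediate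
11 | 6‑(tert‑butyldimethylsilyloxy)‑13,14,15,16‑tetranorlabda‑5,7‑dien‑17,12‑olide (9α‑H, 10β‑CH3) | CC(C)(C)[Si](C)(C)OC1=C2C(C)(C)CCC[C@]2(C)[C@H]2CCOC(=O)C2=C1 | intermediate
12 | 6‑oxo‑13,14,15,16‑tetranorlabd‑7‑en‑17,12‑olide (5α‑H, 9α‑H, 10β‑CH3) | O=C1C=C2C(=O)OCC[C@@H]2[C@@]2(C)CCCC(C)(C)[C@H]12 | intermediate
13 | 6β‑hydroxy‑13,14,15,16‑tetranorlabd‑7‑en‑17,12‑olide | O[C@@H]1C=C2C(=O)OCC[C@@H]2[C@@]2(C)CCCC(C)(C)[C@H]12 | intermediate
14 | tiglic acid | C/C=C(\C)C(=O)O | starting material
15 | 6α‑tigloyloxy‑13,14,15,16‑tetranorlabd‑7‑en‑17,12‑olide | C/C=C(\C)C(=O)O[C@H]1C=C2C(=O)OCC[C@@H]2[C@@]2(C)CCCC(C)(C)[C@H]12 | intermediate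
16 | lithium 12‑hydroxy‑6α‑tigloyloxy‑13,14,15,16‑tetranorlabd‑7‑en‑17‑oate | C/C=C(\C)C(=O)O[C@H]1C=C(C(=O)[O-])[C@H](CCO)[C@@]2(C)CCCC(C)(C)[C@H]12.[Li+] | intermediate
17 | 4‑methoxybenzyl 12‑hydroxy‑6α‑tigloyloxy‑13,14,15,16‑tetranorlabd‑7‑en‑17‑oate | C/C=C(\C)C(=O)O[C@H]1C=C(C(=O)OCc2ccc(OC)cc2)[C@H](CCO)[C@@]2(C)CCCC(C)(C)[C@H]12 | intermediate
18 | 4‑methoxybenzyl 12‑iodo‑6α‑tigloyloxy‑13,14,15,16‑tetranorlabd‑7‑en‑17‑oate | C/C=C(\C)C(=O)O[C@H]1C=C(C(=O)OCc2ccc(OC)cc2)[C@H](CCI)[C@@]2(C)CCCC(C)(C)[C@H]12 | intermediate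
19 | 3‑bromofuran‑2(5H)‑one | O=C1OCC=C1Br | starting material
20 | 12‑(iodozincio) derivative of 18 | C/C=C(\C)C(=O)O[C@H]1C=C(C(=O)OCc2ccc(OC)cc2)[C@H](CC[Zn]I)[C@@]2(C)CCCC(C)(C)[C@H]12 | intermediate
21 | 4‑methoxybenzyl 6α‑tigloyloxylabda‑7,13‑dien‑16,15‑olid‑17‑oate | C/C=C(\C)C(=O)O[C@H]1C=C(C(=O)OCc2ccc(OC)cc2)[C@H](CCC2=CCOC2=O)[C@@]2(C)CCCC(C)(C)[C@H]12 | intermediate
22 | 6α‑tigloyloxylabda‑7,13‑dien‑16,15‑olid‑17‑oic acid (5S,6S,9R,10R), CNP0245290.2 | C/C=C(\C)C(=O)O[C@H]1C=C(C(=O)O)[C@H](CCC2=CCOC2=O)[C@@]2(C)CCCC(C)(C)[C@H]12 | target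

**Step count and risks**

Total steps: 13. Longest linear sequence: 13 steps (1 or 2 → 3 → 6 → 7 → 8 → 9 → 11 → 12 → 13 → 15 → 17 → 18 → 21 → 22).

Steps most likely to fail:

1. Step 6 (proposed new method). The bound Lewis acid may discriminate poorly between the two helical conformers of 10, giving low enantioselectivity. The closed diene 11 may also reopen under the same light, so the mixture settles at a stationary state, and a dark, stepwise Lewis‑acid closure of 10 would not be bound to the conrotatory outcome. Fallback by known chemistry, setting out from 9 and returning at 12: irradiation of 9 without Lewis acid (about 350 nm, degassed pentane/ether, −40 °C), the racemic vitamin‑D‑type photocyclisation, should give 11 together with its mirror image, the enantiomeric silyl dienol ether lactone F1. Hydrolysis of the mixture as in step 7 should give 12 together with the enantiomeric keto lactone F2, and preparative chromatography on a chiral stationary phase separates the two and returns 12.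

2. Step 9. The axial 6β‑hydroxyl lies between two syn‑axial methyl groups, so the alkoxyphosphonium ion may not form, or anti‑elimination across C5–C6 to the 5,7‑diene may win over substitution. Fallback, setting out from 12 and returning at 15: Meerwein–Ponndorf–Verley reduction under equilibrating conditions (Al(OiPr)3, iPrOH/toluene, reflux, acetone not removed) lets hydride transfer reverse until the equatorial alcohol dominates, with no activation at C6. After dilute acid work‑up, which recloses any lactone opened by isopropoxide, this should give 6α‑hydroxy‑13,14,15,16‑tetranorlabd‑7‑en‑17,12‑olide F3. Yamaguchi esterification of F3 with tiglic acid 14 (2,4,6‑trichlorobenzoyl chloride, Et3N, DMAP, toluene) gives 15.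

3. Step 12. The alkylzinc may be protonated or lose β‑hydride before coupling, or zerovalent palladium may insert into the allylic tiglate. Fallback, setting out from 18 and returning at 21: alkylation of the sodium enolate of 3‑(phenylsulfanyl)dihydrofuran‑2(3H)‑one (NaHMDS, THF/DMPU, −78 to 0 °C) with iodide 18 gives the 4‑methoxybenzyl 12‑[2‑oxo‑3‑(phenylsulfanyl)oxolan‑3‑yl] ester F4. Oxidation with mCPBA (1 equiv, CH2Cl2, −78 °C) gives the corresponding sulfoxide F5, and thermolysis (toluene, 110 °C) eliminates benzenesulfenic acid into the ring to give the butenolide 21.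

**Further compounds**

F1 | step 6 | enantiomer of 11, 6‑(tert‑butyldimethylsilyloxy)‑13,14,15,16‑tetranorlabda‑5,7‑dien‑17,12‑olide (9β‑H, 10α‑CH3) | CC(C)(C)[Si](C)(C)OC1=C2C(C)(C)CCC[C@@]2(C)[C@@H]2CCOC(=O)C2=C1
F2 | step 6 | enantiomer of 12, 6‑oxo‑13,14,15,16‑tetranorlabd‑7‑en‑17,12‑olide (5β‑H, 9β‑H, 10α‑CH3) | O=C1C=C2C(=O)OCC[C@H]2[C@]2(C)CCCC(C)(C)[C@@H]12
F3 | step 9 | 6α‑hydroxy‑13,14,15,16‑tetranorlabd‑7‑en‑17,12‑olide | O[C@H]1C=C2C(=O)OCC[C@@H]2[C@@]2(C)CCCC(C)(C)[C@H]12
F4 | step 12 | 4‑methoxybenzyl 12‑[2‑oxo‑3‑(phenylsulfanyl)oxolan‑3‑yl]‑6α‑tigloyloxy‑13,14,15,16‑tetranorlabd‑7‑en‑17‑oate (epimers at the sulfur‑bearing carbon) | C/C=C(\C)C(=O)O[C@H]1C=C(C(=O)OCc2ccc(OC)cc2)[C@H](CCC2(Sc3ccccc3)CCOC2=O)[C@@]2(C)CCCC(C)(C)[C@H]12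
F5 | step 12 | 4‑methoxybenzyl 12‑[2‑oxo‑3‑(phenylsulfinyl)oxolan‑3‑yl]‑6α‑tigloyloxy‑13,14,15,16‑tetranorlabd‑7‑en‑17‑oate (mixture of stereoisomers) | C/C=C(\C)C(=O)O[C@H]1C=C(C(=O)OCc2ccc(OC)cc2)[C@H](CCC2(S(=O)c3ccccc3)CCOC2=O)[C@@]2(C)CCCC(C)(C)[C@H]12
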